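(All runs were generated by integration from invented constants; noise was put on by code.)

Late in the ochre run, at 20.0 min, product reads 61%. The partner charge there is 0.75 equiv, below one equivalent, so partner is the limiting reagent of that run, and you should keep its books.

| flask | starting material | partner | free catalyst | remark |
|---|---|---|---|---|
| blue | 0.50 M | 1.5 equiv | 2 mol% | the very flask that is asked about, followed so far |
| ochre | 0.50 M | 0.75 equiv | 2 mol% | run made earlier |
| flask | 0.50 M | 1.50 equiv | 2 mol% |  |

- blue (time / min: product / %): 0.833: 19; 2.00: 35; 4.00: 63; 6.00: 73
- ochre (time / min: product / %): 1.50: 16; 4.00: 34; 8.00: 50; 20.0: 61

(readings scatter by 2 percentage points)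

- no earlier run changes the charge of free catalyst; that part of a forecast is a guess

- apparent order in partner when 50% of the starting material are converted (percent change of the rate of making product for one percent more partner charged)
- apparent order in free catalyst when 50% of the starting material are converted (percent change of the rate of making product for one percent more free catalyst charged)
- factor on the rate of making product when 50% of the starting material are converted if partner is charged twice over

Count per starting material charged, with e the equivalents of partner charged, x the fraction converted, and one partner booked to each product:

charged: e
booked to product: x
open entry: e − x

In the ochre run at 20.0 min the open entry is 0.140 equiv, and no reading shows where it stands.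

My own reckoning takes the rate as k′(1 − x)(e − x), with k′ a constant per minute. Integrated, this gives:

k′t = ln[(e − x) / (e(1 − x))] / (e − 1)

The blue run at 4.00 min reads 0.225 /min, and the ochre run at 4.00 min reads 0.188 /min. With the rate following the open entry, one percent more charge moves the rate at fixed x by the leverage:

L = e / (e − x)

For the flask at 50% conversion the leverage is 1.50, and doubling the charge gives (e + e − x)/(e − x) = 2.50. No run changes the free catalyst, so I reckon nothing for it.

The forecast prints 1.4, 2.4 and 1. Its first two sit a little under my values, and of the third it says “Catalyst order is a guess”.

The flask gives 1.5 in partner, 2.34 on doubling and 1.5 in free catalyst; the leverage of 1.50 stands level with the first, and the forecast parts on the catalyst.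

    starting material + free catalyst → catalyst intermediate A (k = 17.0 /M/s)
    partner + catalyst intermediate A → catalyst intermediate B (k = 0.300 /M/s)
    catalyst intermediate B → free catalyst + product (k = 4.10 /s)
    2 partner → homo dimer (k = 0.00200 /M/s)
    2 catalyst intermediate B ⇌ resting dimer, settled at all times (K = 220 /M)

On the books above, the ochre run at 50% conversion has an open entry of 0.250 equiv and a leverage of 3.00. At 20.0 min the flask's step from catalyst intermediate A uses partner 19 times as fast as homo dimer formation does. Yet the 0.119 M of homo dimer standing then holds 0.238 M of the 0.750 M partner charged.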